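**Retrosynthetic overview**

1. The target is the C2-symmetric core 2,5-dihydroxy-3,6-bis(5-prenylindol-3-yl)-1,4-benzoquinone with one enolic OH exchanged for OOH (a vinylogous peroxy acid). This exchange is made last, by mono-triflation of the symmetric dihydroxyquinone and addition–elimination with H2O2.
2. Enabling feature: in the central six-membered ring the indolyl-bearing carbons C3 and C6 are each flanked by an enol carbon (C2, C5) and a carbonyl carbon (C4, C1). The ring is therefore the enol tautomer of a 3,6-diaryl-cyclohexane-1,2,4,5-tetraone, that is, two identical Ar–CH–C(=O)–C(=O) units joined head to tail, and needs no redox adjustment.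
3. Key disconnection: both C(indolyl)–C(=O) ring bonds (C3–C4 and C6–C1). This leads to two molecules of one monomer, a (Z)-5-(indol-3-ylmethylidene)-2,2-dimethyl-1,3-dioxolan-4-one. Its temporary dioxolanone ring masks the ketone as an enol acetal and activates the carboxyl carbon; a methoxide-triggered Claisen–Dieckmann cascade closes the quinone ring, expels acetone and removes the N-Boc groups in the same flask.
4. The monomer comes from a commercial indol-5-ylboronate by prenylation, C3-formylation, N-Boc protection and aldol condensation with glycolic acid acetonide.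
5. Ring order: both indole bicycles are bought intact, the dioxolanone is a bought temporary ring, and the central quinone ring is the only ring constructed and the last ring of the skeleton to be closed.

Key step: step 6

Remark on the chemistry: the hydroperoxy-quinone is assumed to tolerate brief handling at 0 °C and pH 3–7 in the dark when traces of transition metals are sequestered; the last step and its work-up are planned on that basis.

**Route**

Step 1
Reactants: 1 5-(4,4,5,5-tetramethyl-1,3,2-dioxaborolan-2-yl)-1H-indole; 2 1-bromo-3-methylbut-2-ene (prenyl bromide)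
Product: 3 5-(3-methylbut-2-en-1-yl)-1H-indole
Conditions: Pd(PPh3)4 (5 mol %), CsF (3 equiv), THF, 65 °C
Reagents that add atoms: none
Why: Suzuki–Miyaura-type allyl–aryl cross-coupling in which oxidative addition of prenyl bromide to zerovalent palladium gives a 1,1-dimethylallyl palladium species that takes up the indol-5-yl group from the fluoride-activated boronate and reductively eliminates at the unsubstituted allyl terminus, so that the linear prenyl arene is expected and the free indole N–H is tolerated.

Step 2
Reactants: 3 5-(3-methylbut-2-en-1-yl)-1H-indole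
Product: 5 aldehyde 5-(3-methylbut-2-en-1-yl)-1H-indole-3-carbaldehyde, via iminium chloride 4 (not isolated)
Conditions: POCl3 (1.1 equiv), DMF, 0 → 20 °C; then aq. NaOH, 0 → 40 °C
Reagents that add atoms: N,N-dimethylformamide CN(C)C=O; water O
Why: Vilsmeier–Haack formylation, in which the chloroiminium salt attacks the most nucleophilic position C3 of the N–H indole far faster than it reacts with the trisubstituted alkene, and the iminium salt 4 is hydrolysed by aqueous NaOH.

Step 3
Reactants: 5 5-(3-methylbut-2-en-1-yl)-1H-indole-3-carbaldehyde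
Product: 6 tert-butyl 3-formyl-5-(3-methylbut-2-en-1-yl)-1H-indole-1-carboxylate
Conditions: Boc2O (1.2 equiv), DMAP (cat.), MeCN, 20 °C
Reagents that add atoms: di-tert-butyl dicarbonate CC(C)(C)OC(=O)OC(=O)OC(C)(C)C
Why: DMAP-catalysed N-acylation (carbamate formation) of the acidic N–H of a 3-formylindole, which removes the acidic proton and raises the electrophilicity of the aldehyde for the aldol step.

Step 4
Reactants: 6 tert-butyl 3-formyl-5-(3-methylbut-2-en-1-yl)-1H-indole-1-carboxylate; 7 2,2-dimethyl-1,3-dioxolan-4-one
Product: 8 tert-butyl 3-[(2,2-dimethyl-5-oxo-1,3-dioxolan-4-yl)(hydroxy)methyl]-5-(3-methylbut-2-en-1-yl)-1H-indole-1-carboxylate (racemic mixture of diastereomers)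
Conditions: 7, LiN(i-Pr)2 (1.1 equiv), THF, −78 °C, 10 min; then 6, −78 °C; AcOH quench at −78 °C
Reagents that add atoms: none
Why: aldol addition of the briefly pre-formed lithium enolate of the glycolic acid acetonide to the activated aldehyde at low temperature, the two new stereocentres being formed without control because both are destroyed in step 5.

Step 5
Reactants: 8 aldol adduct (mixture of diastereomers)
Product: 10 tert-butyl 3-[(Z)-(2,2-dimethyl-5-oxo-1,3-dioxolan-4-ylidene)methyl]-5-(3-methylbut-2-en-1-yl)-1H-indole-1-carboxylate, via mesylate 9 (not isolated)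
Conditions: MsCl (1.5 equiv), Et3N (3 equiv), CH2Cl2, 0 °C; then DBU (1.5 equiv), 20 °C
Reagents that add atoms: none
Why: mesylation followed by base-induced elimination (E1cB through the lactone enolate) to the conjugated alkylidene dioxolanone, for which the Z isomer (indolyl cis to the ring oxygen) is the thermodynamically preferred geometry, and any E isomer converges on the same enolate in step 6.

Step 6
Reactants: 10 tert-butyl 3-[(Z)-(2,2-dimethyl-5-oxo-1,3-dioxolan-4-ylidene)methyl]-5-(3-methylbut-2-en-1-yl)-1H-indole-1-carboxylate (two molecules)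
Product: 14 cochliodinol (2,5-dihydroxy-3,6-bis[5-(3-methylbut-2-en-1-yl)-1H-indol-3-yl]cyclohexa-2,5-diene-1,4-dione), via methyl ester sodium enolate 11 (not isolated), via acyclic triketo ester enolate 12 (not isolated), via bis-Boc dihydroxyquinone 13 (not isolated)
Conditions: NaOMe (0.15 equiv), Cs2CO3 (2.5 equiv, powdered), THF, 20 → 45 °C, argon; then NaOMe (6 equiv), MeOH, 55 °C; 1 M HCl to pH 3
Reagents that add atoms: none
Why: Proposed new method: a catalytic amount of methoxide opens the acylal-type lactone carbonyl of one molecule of 10 with loss of acetone to give the enolate 11, the indolyl-bearing carbon of 11 is acylated by the lactone carbonyl of a second molecule of 10 (second loss of acetone) to give the open-chain enolate 12, and the terminal enolate carbon of 12 then attacks the methyl ester and expels methoxide, which re-enters the cycle. The closest known reaction types are the C-acylation of ester enolates by 5-ylidene-1,3-dioxolan-4-ones, the alkoxide-mediated self-condensation of 2-oxo esters to 3,6-disubstituted 2,5-dihydroxy-1,4-benzoquinones (Claisen then Dieckmann condensation) and the base-induced rearrangement of isomeric enol lactones into such quinones. The one ring that is closed is the six-membered carbocycle, built through both C(indolyl)–C(=O) bonds, the first intermolecularly and the second by a 6-(enolexo)-exo-trig Dieckmann closure, and the resulting cyclohexane-1,2,4,5-tetraone is the keto tautomer of the dihydroxyquinone, so the ring appears at the correct oxidation level. No stereocentre is created and the Z geometry of 10 is erased on enolisation. The step needs head-to-tail C-acylation instead of aldol dimerisation to a butenolide, and this is secured because neither partner has a free ketone (one is an enolate, the other an enol acetal), the acyl carbon is the only electrophilic site and the enolate carbon next to the indole the only carbon nucleophile, while O-acylated isomers are reopened by methoxide and the doubly deprotonated quinone is the thermodynamic sink. Cs2CO3 serves as a proton sink that keeps the enols deprotonated but is too weak to enolise the liberated acetone or to open 10 itself, so that a small stationary amount of 11 always meets an excess of 10, and the final excess of NaOMe in MeOH removes both indole N-Boc groups of 13 as tert-butyl methyl carbonate.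

Step 7
Reactants: 14 cochliodinol
Product: 15 4-hydroxy-3,6-dioxo-2,5-bis[5-(3-methylbut-2-en-1-yl)-1H-indol-3-yl]cyclohexa-1,4-dien-1-yl trifluoromethanesulfonate
Conditions: i-Pr2NEt (2.2 equiv), Tf2O (1.0 equiv, slow addition), CH2Cl2, −78 °C; cold aq. NaH2PO4 wash; used at once
Reagents that add atoms: trifluoromethanesulfonic anhydride O=S(=O)(OS(=O)(=O)C(F)(F)F)C(F)(F)F
Why: O-sulfonylation (enol triflate formation) of a vinylogous carboxylate as practised on 2-hydroxy-1,4-quinones, in which the bis(ammonium) dianion of 14 is markedly more nucleophilic than the mono-triflated monoanion so that one equivalent of Tf2O at −78 °C is expected to stop after the first triflation, while the amine base does not deprotonate the indole N–H.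

Step 8
Reactants: 15 mono-triflate
Product: 16 hydroperoxycochliodinol (2-hydroperoxy-5-hydroxy-3,6-bis[5-(3-methylbut-2-en-1-yl)-1H-indol-3-yl]cyclohexa-2,5-diene-1,4-dione)
Conditions: H2O2 (30% aq., 10 equiv), Na2HPO4/NaH2PO4 buffer pH 7.5 containing DTPA, THF, 0 °C, dark; NaH2PO4 to pH 4, extraction, chromatography at low temperature
Reagents that add atoms: hydrogen peroxide OO
Why: nucleophilic vinylic substitution (addition–elimination) by hydrogen peroxide at the triflate-bearing quinone carbon, the reaction type by which chlorinated 1,4-benzoquinones and their chloro-hydroxy anions exchange halide for a hydroperoxy group at neutral pH, in which the alpha-effect nucleophile outcompetes water, triflate is the only nucleofuge and the ionised enol on the opposite side of the ring prevents a second substitution.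

**Compound list**

1 | 5-(4,4,5,5-tetramethyl-1,3,2-dioxaborolan-2-yl)-1H-indole | CC1(C)OB(OC1(C)C)c1ccc2[nH]ccc2c1 | starting material
2 | 1-bromo-3-methylbut-2-ene (prenyl bromide) | CC(C)=CCBr | starting material
3 | 5-(3-methylbut-2-en-1-yl)-1H-indole | CC(C)=CCc1ccc2[nH]ccc2c1 | intermediate
4 | N-methyl-N-{[5-(3-methylbut-2-en-1-yl)-1H-indol-3-yl]methylidene}methanaminium chloride (formed in the flask) | CC(C)=CCc1ccc2[nH]cc(C=[N+](C)C)c2c1.[Cl-] | intermediate
5 | 5-(3-methylbut-2-en-1-yl)-1H-indole-3-carbaldehyde | CC(C)=CCc1ccc2[nH]cc(C=O)c2c1 | intermediate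
6 | tert-butyl 3-formyl-5-(3-methylbut-2-en-1-yl)-1H-indole-1-carboxylate | CC(C)=CCc1ccc2c(c1)c(C=O)cn2C(=O)OC(C)(C)C | intermediate
7 | 2,2-dimethyl-1,3-dioxolan-4-one | CC1(C)OCC(=O)O1 | starting material
8 | tert-butyl 3-[(2,2-dimethyl-5-oxo-1,3-dioxolan-4-yl)(hydroxy)methyl]-5-(3-methylbut-2-en-1-yl)-1H-indole-1-carboxylate, racemic mixture of diastereomers | CC(C)=CCc1ccc2c(c1)c(cn2C(=O)OC(C)(C)C)C(O)C1OC(C)(C)OC1=O | intermediate
9 | methanesulfonate of 8, mixture of diastereomers (formed in the flask) | CC(C)=CCc1ccc2c(c1)c(cn2C(=O)OC(C)(C)C)C(OS(C)(=O)=O)C1OC(C)(C)OC1=O | intermediate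
10 | tert-butyl 3-[(Z)-(2,2-dimethyl-5-oxo-1,3-dioxolan-4-ylidene)methyl]-5-(3-methylbut-2-en-1-yl)-1H-indole-1-carboxylate | CC(C)=CCc1ccc2c(c1)c(cn2C(=O)OC(C)(C)C)/C=C1\OC(C)(C)OC1=O | intermediate
11 | sodium (Z)-enolate of methyl 3-[1-(tert-butoxycarbonyl)-5-(3-methylbut-2-en-1-yl)indol-3-yl]-2-oxopropanoate (formed in the flask; counter-ion sodium or caesium) | [Na+].COC(=O)/C([O-])=C/c1cn(C(=O)OC(C)(C)C)c2ccc(CC=C(C)C)cc12 | intermediate
12 | sodium enolate of methyl 3,6-bis[1-(tert-butoxycarbonyl)-5-(3-methylbut-2-en-1-yl)indol-3-yl]-2,4,5-trioxohexanoate (formed in the flask; enolate geometry not defined) | [Na+].COC(=O)C(=O)C(c1cn(C(=O)OC(C)(C)C)c2ccc(CC=C(C)C)cc12)=C([O-])C(=O)Cc1cn(C(=O)OC(C)(C)C)c2ccc(CC=C(C)C)cc12 | intermediate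
13 | 2,5-dihydroxy-3,6-bis[1-(tert-butoxycarbonyl)-5-(3-methylbut-2-en-1-yl)indol-3-yl]cyclohexa-2,5-diene-1,4-dione (formed in the flask as its dianion) | CC(C)=CCc1ccc2c(c1)c(cn2C(=O)OC(C)(C)C)C1=C(O)C(=O)C(=C(O)C1=O)c1cn(C(=O)OC(C)(C)C)c2ccc(CC=C(C)C)cc12 | intermediate
14 | cochliodinol, 2,5-dihydroxy-3,6-bis[5-(3-methylbut-2-en-1-yl)-1H-indol-3-yl]cyclohexa-2,5-diene-1,4-dione | CC(C)=CCc1ccc2[nH]cc(C3=C(O)C(=O)C(c4c[nH]c5ccc(CC=C(C)C)cc45)=C(O)C3=O)c2c1 | intermediate
15 | 4-hydroxy-3,6-dioxo-2,5-bis[5-(3-methylbut-2-en-1-yl)-1H-indol-3-yl]cyclohexa-1,4-dien-1-yl trifluoromethanesulfonate | CC(C)=CCc1ccc2[nH]cc(C3=C(O)C(=O)C(c4c[nH]c5ccc(CC=C(C)C)cc45)=C(OS(=O)(=O)C(F)(F)F)C3=O)c2c1 | intermediate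
16 | hydroperoxycochliodinol, 2-hydroperoxy-5-hydroxy-3,6-bis[5-(3-methylbut-2-en-1-yl)-1H-indol-3-yl]cyclohexa-2,5-diene-1,4-dione (no stereocentre) | CC(C)=CCc1ccc2[nH]cc(C3=C(O)C(=O)C(c4c[nH]c5ccc(CC=C(C)C)cc45)=C(OO)C3=O)c2c1 | target

**Step count and risks**

Total step count: 8 steps. Longest linear sequence: 8 steps (from 1 to 16).

Steps most likely to fail:

Step 6 (proposed new method). The stabilised enolate may be acylated at oxygen or too slowly at carbon, methanolysis may consume the monomer faster than the carbon–carbon bond forms, or the open-chain intermediate may fragment by retro-Claisen cleavage instead of cyclising. The fallback uses known quinone arylation and hydrolysis chemistry; it sets out from 3 and comes back at 14. Conjugate addition of 3 to commercial 2,5-dichloro-1,4-benzoquinone under InBr3 catalysis in THF, with re-oxidation of the hydroquinone adduct by DDQ, is expected to give 2,5-dichloro-3-[5-(3-methylbut-2-en-1-yl)-1H-indol-3-yl]cyclohexa-2,5-diene-1,4-dione F1. A second addition of 3 and re-oxidation is expected to give 2,5-dichloro-3,6-bis[5-(3-methylbut-2-en-1-yl)-1H-indol-3-yl]cyclohexa-2,5-diene-1,4-dione F2. Exchange of both vinylogous acid chlorides with NaOH in aqueous MeOH at reflux, followed by acidification, then gives 14; in this fallback the quinone ring is bought and not built.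

Step 8. The hydroperoxide may be lost after it forms by homolysis of the O–O bond or by metal-catalysed decomposition, hydroperoxide may attack sulfur instead of carbon and return 14, or the hydroxyquinone ring may be cleaved oxidatively. The fallback sets out from 15 and comes back at 16 and introduces the peroxide in capped form. Compound 15 is treated with the known reagent 2-methoxyprop-2-yl hydroperoxide and Cs2CO3 in THF at 0 °C to give the peroxyketal 2-hydroxy-5-[(2-methoxypropan-2-yl)peroxy]-3,6-bis[5-(3-methylbut-2-en-1-yl)-1H-indol-3-yl]cyclohexa-2,5-diene-1,4-dione F3. This can be purified as a perester-type compound and is unmasked only at the end with AcOH in THF–H2O at 0 °C to give 16.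

Step 7. Triflation may run on to the bis-triflate or stop short, giving mixtures, and the triflate may hydrolyse during handling. The fallback sets out from 14 and comes back at 15 and replaces stoichiometric mono-activation by exhaustive activation and self-limiting hydrolysis. Compound 14 is treated with Tf2O (2.5 equiv) and 2,6-lutidine in CH2Cl2 at −78 °C to give the bis-triflate 3,6-dioxo-2,5-bis[5-(3-methylbut-2-en-1-yl)-1H-indol-3-yl]cyclohexa-1,4-diene-1,4-diyl bis(trifluoromethanesulfonate) F4. One equivalent of aqueous NaHCO3 in THF at 0 °C then hydrolyses one triflate; the enolate anion so formed deactivates the quinone toward a second substitution, and 15 is expected.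

**Further compounds**

F1 | step 6 | 2,5-dichloro-3-[5-(3-methylbut-2-en-1-yl)-1H-indol-3-yl]cyclohexa-2,5-diene-1,4-dione | CC(C)=CCc1ccc2[nH]cc(C3=C(Cl)C(=O)C=C(Cl)C3=O)c2c1
F2 | step 6 | 2,5-dichloro-3,6-bis[5-(3-methylbut-2-en-1-yl)-1H-indol-3-yl]cyclohexa-2,5-diene-1,4-dione | CC(C)=CCc1ccc2[nH]cc(C3=C(Cl)C(=O)C(c4c[nH]c5ccc(CC=C(C)C)cc45)=C(Cl)C3=O)c2c1
F3 | step 8 | 2-hydroxy-5-[(2-methoxypropan-2-yl)peroxy]-3,6-bis[5-(3-methylbut-2-en-1-yl)-1H-indol-3-yl]cyclohexa-2,5-diene-1,4-dione | CC(C)=CCc1ccc2[nH]cc(C3=C(O)C(=O)C(c4c[nH]c5ccc(CC=C(C)C)cc45)=C(OOC(C)(C)OC)C3=O)c2c1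
F4 | step 7 | 3,6-dioxo-2,5-bis[5-(3-methylbut-2-en-1-yl)-1H-indol-3-yl]cyclohexa-1,4-diene-1,4-diyl bis(trifluoromethanesulfonate) | CC(C)=CCc1ccc2[nH]cc(C3=C(OS(=O)(=O)C(F)(F)F)C(=O)C(c4c[nH]c5ccc(CC=C(C)C)cc45)=C(OS(=O)(=O)C(F)(F)F)C3=O)c2c1
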